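93.1% of the Q charged to the elm flask comes out as D, on the mean of its plateau readings. Carry this number as the yield per Q: the D on the plateau divided by the Q charged, in the same moles.

| flask | E | Q | temperature | remark | time |
|---|---|---|---|---|---|
| elm | 0.045 M | 0.0315 M | 5 °C | the very flask that is asked about, followed so far |  |
| cedar | 0.045 M | 0.0315 M | −10 °C | run made earlier |  |
| flask | 0.045 M | 0.0315 M | 5 °C |  | 3.0 min |

| run | time / min | D / % |
|---|---|---|
| elm | 0.200 | 47.7 |
| elm | 0.333 | 63.6 |
| elm | 0.417 | 64.9 |
| elm | 0.667 | 65.6 |
| elm | 1.00 | 65.1 |
| elm | 1.50 | 65.2 |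
| elm | 2.50 | 64.9 |
| cedar | 0.417 | 22.4 |
| cedar | 0.667 | 33.2 |
| cedar | 0.833 | 39.0 |
| cedar | 1.33 | 54.5 |
| cedar | 2.00 | 66.8 |
| cedar | 3.00 | 66.9 |
| cedar | 5.00 | 66.7 |

(standard deviation of a reading: 0.3 percentage points)

1. D, in percent of the E first charged, at 3.0 min
2. the remedy with the largest gain of D, or "none" below 2 percentage points (Thursday's / Sunday's / Friday's / Monday's / none)
3. D present, with what was taken out counted in, in percent of the E first charged, after Thursday's
4. D present, with what was taken out counted in, in percent of the E first charged, after Sunday's

- Thursday's: at 3.0 min add Q, 50.0% of the amount charged, then wait 50 s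
- Sunday's: at 3.0 min raise the temperature by 10 K, then wait 50 s
- Friday's: change nothing and wait 50 s more
- Monday's: at 3.0 min take out 90% of the D then present, then wait 50 s

- what is taken out of D is counted as made
- additions bring no volume worth counting

Build the flask one process at a time, and reckon with what is left. Take the main step by itself. In the cedar run, the fraction of E not yet turned to D falls with a steady constant, 0.608 min⁻¹ at 0.417 min and 0.592 min⁻¹ at 1.33 min, so the step reads as first order in E. The first elm reading gives 3.24 min⁻¹, and by this step the fraction left in the flask at 3.0 min is 0.00601%.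

Now add the cost in Q. Suppose each E that leaves takes one Q. Then cQ/cE of 70.0% is the ceiling, and the elm readings do stop abruptly, by 0.667 min. Add the side path last. The plateau read in the elm run, 65.2%, lies below that ceiling, so by these readings 6.90% of the Q went to something other than D. In the colder cedar run the yield per Q reads 95.4%, which is higher.

My own reckoning follows. D in the flask stays at the plateau, and I expect nothing from waiting, warming or taking D out. At 3.0 min, before Thursday's, I reckon the E left at 30.0% of the charge, and the Q that Thursday's adds, 35.0% on the same scale, exceeds it. After 50 s, 6.72% of that E remains. The part reacted yields D at 93.1%, which gives 91.3%.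

The forecast says 65.1% now, Thursday's as best, 96% after Thursday's and 65.1% after Sunday's. Its ground: “A sharp stop like this suggests Q has run out rather than an equilibrium being approached”. We part on Thursday's: it takes 35% of E as remaining, and my figure is lower.

The flask gives 65.1%, Thursday's as best with a gain of 26 percentage points, 91.2% after Thursday's and 65.1% after Sunday's.

    E ⇌ L (K = 0.00256, k = 0.0575 s⁻¹, Ea = 70.0 kJ mol⁻¹, ΔH = −29.0 kJ mol⁻¹)
    L ⇌ X (K = 0.653, k = 29.1 s⁻¹, Ea = 56.0 kJ mol⁻¹, ΔH = −44.0 kJ mol⁻¹)
    Q + L → D (k = 50400 M⁻¹ s⁻¹, Ea = 32.0 kJ mol⁻¹)
    Q + X → J (k = 3.10 × 10⁵ M⁻¹ s⁻¹, Ea = 17.0 kJ mol⁻¹)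
    (constants at 5 °C)

Q is the limiting reagent: at 3.00 min the flask holds 0% of its Q and 29.9% of its E. Take away the shrinking supply of Q and the same flask gives 98.2%, not 65.1%. The yield per Q read from the elm run, 93.1%, has its counterpart in the flask: the Q spent stands as D 65.1% and J 4.87%, both in percent of the E charged.

Now take the neighbour charged with 0.11 M of E, the same Q and temperature. The yield per Q gives 26.7% of its E as D. The computed result is 26.7%, with Q at 0% and E at 71.1%.

All runs are calculated for substances that don't exist; noise was put on by code.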